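The numbers of this flask were set for the occasion.

The pitfall in this flask is to treat target as an end point: target is also a reagent for substrate, and step 3 has a larger constant than step 1.

| setting | Friday's | Wednesday's | Saturday's |
|---|---|---|---|
| substrate | 0.057 M | 0.057 M | 0.057 M |
| partner | 1.50 equiv | 1.50 equiv | 1.50 equiv |
| temperature | 70 °C | 80 °C | 90 °C |
| time | 1.5 h | 1.5 h | 1.5 h |

    substrate + partner → target (k1 = 0.0047 /M/s, Ea1 = 57.0 kJ/mol)
    substrate + partner → isomer of the product (k2 = 5.7 × 10⁻⁵ /M/s, Ea2 = 82.0 kJ/mol)
    substrate + target → side product (k3 = 0.024 /M/s, Ea3 = 63.0 kJ/mol)
    substrate + partner → second isomer (k4 = 3.9 × 10⁻⁴ /M/s, Ea4 = 70.0 kJ/mol)
    target → over-reaction product (k5 = 6.5 × 10⁻⁵ /s, Ea5 = 102 kJ/mol)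
    (constants at 70 °C)

- percent here means substrate units held: one side product counts as two
- constants are those at 70 °C; use the activation energies for any other temperature

- which of these there is most of at the end, counted by the substrate in it, Friday's (over-reaction product / substrate / side product / second isomer / target)
- which of these there is most of at the end, counted by the substrate in it, Wednesday's (over-reaction product / substrate / side product / second isomer / target)
- which of these there is most of at the end, counted by the substrate in it, Saturday's (over-reaction product / substrate / side product / second isomer / target)
- amount of the one of these that there is most of at the end, in percent of the substrate charged, Friday's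
- amount of the one of these that there is most of at the end, in percent of the substrate charged, Wednesday's
- amount of the one of these that there is most of at the end, in percent of the substrate charged, Saturday's

In the first instants of Friday's there is no target, so step 1 carries the flask: the half-life of substrate by step 1 alone is 0.48 h, shorter than 5.8 h by step 4 alone and 40 h by step 2 alone. The first target meets substrate near its charge. With substrate as charged on Friday's, the half-life of target by step 3 is 0.14 h, shorter than the 3.0 h by step 5 alone.

So the reckoning expects target to stop rising soon. Steps 1 and 3 both carry substrate as a factor, and it cancels in their ratio. The reckoning therefore puts target, as a steady-state intermediate, at the fraction of the charge where step 3 removes it as fast as step 1 makes it. Call this the balance level: k1 over k3, times the equivalents of partner present. Each side product takes one partner and two substrates, so a charge of substrate spent on side product takes about 0.5 equiv of partner, and the reckoning uses the 1.00 equiv that this leaves. That puts the balance level of Friday's at 19.6%.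

With target at the balance level, steps 1 and 3 use substrate equally, so the reckoning has substrate fall pseudo-first-order at the summed rate of the two. Counted that way, Friday's gives substrate 2.89 turnovers, which leaves 5.56% of the charge.

Toward the end, the substrate units are shared out by subtraction. Besides the substrate left and the balance level, two small items come off. One is the leak, what step 5 pulls from target during the life of substrate: 2.38% on Friday's. The other is the isomers, made beside about 0.5 of the charge of target: 4.76% on Friday's. What remains is side product, 67.7% on Friday's.

Warming lowers the balance level to 18.5% on Wednesday's and 17.4% on Saturday's. For the same two flasks, in the same order, the turnovers rise to 5.09 and 8.69, the leak to 3.50% and 5.04%, and the isomers to 5.50% and 6.31%. The subtraction then gives 71.9% on Wednesday's and 71.2% on Saturday's. The leader by this reckoning is side product on Friday's, side product on Wednesday's and side product on Saturday's.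

The forecast names side product in each flask, at 64%, 65% and 61% for Friday's, Wednesday's and Saturday's, on the ground that “each side product counts for two substrate units”; on Saturday's it stands lower than the reckoning here.

Friday's gives side product at 67.8%. Wednesday's gives side product at 70.8%. Saturday's gives side product at 69.2%.

On Saturday's, target and over-reaction product together hold 23.3%, against 22.4% from the balance level and leak. Part of what side product lacks on Saturday's goes through two steps acting together: with step 5 struck out it stands at 76.1%, with step 4 struck out at 74.3%, against 69.2%.

At 115 °C, the reckoning gives the neighbour of Saturday's a balance level of 15.3% and a leak of 11.6%, which with its isomers leaves 64.4% for side product. The simulation of that neighbour gives side product at 60.5%.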